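The central ring is twofold symmetric. Cutting its two C(=O)–C(OMe) bonds leaves two identical three-carbon units, each an indol-3-yl-bearing ring carbon flanked by one carbonyl carbon and one methoxy-bearing carbon. Each unit is the acyclic ester methyl (E)-3-methoxy-2-(indol-3-yl)acrylate: its ester carbon becomes a quinone C=O and its vinylic C–H carbon a C–OMe carbon. Lithiation of that C–H and head-to-tail double acylation of two molecules should form both ring bonds, close the quinone ring at its final oxidation level and deliver the target directly from a non-quinonoid precursor.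

Key step: step 5

Assumption: the target has no stereocentre, so the only stereochemical element the route has to control is the alkene geometry of compounds 7 to 10.

Step 1
Reactants: 1 9-borabicyclo[3.3.1]nonane (9-BBN-H, commercial THF solution); 2 3-methylbuta-1,2-diene
Product: 3 9-(3-methylbut-2-en-1-yl)-9-borabicyclo[3.3.1]nonane (B-prenyl-9-BBN), kept as a THF solution
Conditions: THF, 0 °C to rt (2 in slight excess, excess removed under vacuum so that no B–H remains)
Reagents that add atoms: none
Why: Hydroboration of the allene places boron on the unsubstituted terminal carbon and hydrogen on the central carbon, which should give the allylic borane directly (known hydroboration of 1,1-disubstituted allenes with 9-BBN-H).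

Step 2
Reactants: 4 methyl 2-(1H-indol-3-yl)acetate; 3 B-prenyl-9-BBN
Product: 6 methyl 2-[2-(2-methylbut-3-en-2-yl)-1H-indol-3-yl]acetate, via 3-chloroindolenine 5 (not isolated)
Conditions: t-BuOCl (1.0 equiv), Et3N, THF, −78 °C; then 3 in THF, −78 °C to rt; aqueous work-up
Reagents that add atoms: tert-butyl hypochlorite, CC(C)(C)OCl (supplies the chlorine of intermediate 5 only; it is lost again on the way to 6)
Why: Electrophilic chlorination at C3 gives chloroindolenine 5, whose C=N bond is allylated by 3 through a six-membered transition state with allylic transposition, so that the quaternary carbon bonds to C2, and loss of HCl restores the indole (known reverse prenylation of 3-substituted indoles by the chloroindolenine and allylborane sequence).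

Step 3
Reactants: 6 methyl 2-[2-(2-methylbut-3-en-2-yl)-1H-indol-3-yl]acetate
Product: 7 methyl (Z)-3-hydroxy-2-[2-(2-methylbut-3-en-2-yl)-1H-indol-3-yl]prop-2-enoate (chelated enol form of the α-formyl ester)
Conditions: NaH (3 equiv), HCO2Me (excess), THF, 0 °C to rt; AcOH
Reagents that add atoms: methyl formate, COC=O
Why: Crossed Claisen condensation of the ester enolate with non-enolisable methyl formate, driven by formation of the stabilised sodium enolate of the product; the extra NaH only deprotonates the indole N–H, which is restored on quenching.

Step 4
Reactants: 7 methyl (Z)-3-hydroxy-2-[2-(2-methylbut-3-en-2-yl)-1H-indol-3-yl]prop-2-enoate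
Product: 8 methyl (E)-3-methoxy-2-[2-(2-methylbut-3-en-2-yl)-1H-indol-3-yl]prop-2-enoate
Conditions: Me2SO4, K2CO3, DMF, rt
Reagents that add atoms: dimethyl sulfate, COS(=O)(=O)OC
Why: O-Alkylation of the potassium enolate of the formyl ester with the hard electrophile dimethyl sulfate, the standard entry to β-methoxyacrylates, should give the (E) isomer, because the enolate prefers the extended form with its oxygen anti to the ester and (E) is also the more stable enol ether, while the indole N–H is not deprotonated by K2CO3.

Step 5
Reactants: 8 methyl (E)-3-methoxy-2-[2-(2-methylbut-3-en-2-yl)-1H-indol-3-yl]prop-2-enoate (two molecules)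
Product: 11 2,5-dimethoxy-3,6-bis[2-(2-methylbut-3-en-2-yl)-1H-indol-3-yl]cyclohexa-2,5-diene-1,4-dione (target CNP0331285.0), via dilithio acrylate 9 (not isolated), via open-chain lithio keto ester 10 (not isolated)
Conditions: LiTMP (2.3 equiv, from 2,2,6,6-tetramethylpiperidine and n-BuLi), THF, −95 °C; then −95 to −20 °C; AcOH
Reagents that add atoms: lithium 2,2,6,6-tetramethylpiperidide, [Li]N1C(C)(C)CCCC1(C)C (supplies the lithium of intermediates 9 and 10 only; no reagent atom remains in 11)
Why: Proposed new method: the first equivalent of LiTMP removes the indole N–H and the second removes the single vinylic C–H, which is acidified by the α-methoxy group and lies cis to the lithium-chelating ester carbonyl, to give 9; on warming, the C–Li carbon of one molecule should acylate at the ester of a second (loss of LiOMe) to form the first C(OMe)–C(=O) bond in 10, whose remaining C–Li carbon then attacks the remaining ester to form the second. The closest known reaction types are the directed β-lithiation of β-alkoxyacrylates with trapping by carbonyl electrophiles, the acylation of organolithium reagents by esters and the Parham-type anionic cyclisation onto an ester, and what is new is their combination into a [3+3] cyclodimerisation that ends in a quinone. The six-membered ring closes by 6-exo-trig attack of the vinyllithium on the ester carbonyl, with all six ring atoms already sp2 and no redox adjustment needed. No stereocentre is formed. The step needs head-to-tail regiochemistry, which is inherent because each monomer has exactly one nucleophilic and one electrophilic terminus, and it needs the (E) geometry of 8, which puts lithium and ester cis on each double bond so that both acylations and the ring closure are geometrically possible. The main selectivity risk is a further addition of vinyllithium to the new ketone or quinone carbonyls, which should be held back by the low temperature, by the flanking 2-tert-alkylindolyl groups and by the electron-rich N-lithioindolyl donors.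

Compound list
1 | 9-borabicyclo[3.3.1]nonane (9-BBN-H, written as the monomer) | B1C2CCCC1CCC2 | starting material
2 | 3-methylbuta-1,2-diene | C=C=C(C)C | starting material
3 | 9-(3-methylbut-2-en-1-yl)-9-borabicyclo[3.3.1]nonane (B-prenyl-9-BBN) | CC(C)=CCB1C2CCCC1CCC2 | intermediate
4 | methyl 2-(1H-indol-3-yl)acetate | COC(=O)Cc1c[nH]c2ccccc12 | starting material
5 | methyl 2-(3-chloro-3H-indol-3-yl)acetate (racemic 3-chloroindolenine, not isolated) | COC(=O)CC1(Cl)C=Nc2ccccc21 | intermediate
6 | methyl 2-[2-(2-methylbut-3-en-2-yl)-1H-indol-3-yl]acetate | COC(=O)Cc1c(C(C)(C)C=C)[nH]c2ccccc12 | intermediate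
7 | methyl (Z)-3-hydroxy-2-[2-(2-methylbut-3-en-2-yl)-1H-indol-3-yl]prop-2-enoate (enol of the α-formyl ester, OH cis to the ester) | COC(=O)/C(=C\O)c1c(C(C)(C)C=C)[nH]c2ccccc12 | intermediate
8 | methyl (E)-3-methoxy-2-[2-(2-methylbut-3-en-2-yl)-1H-indol-3-yl]prop-2-enoate (OMe trans to the ester, vinylic H cis to the ester) | CO/C=C(/C(=O)OC)c1c(C(C)(C)C=C)[nH]c2ccccc12 | intermediate
9 | methyl 3-lithio-3-methoxy-2-[1-lithio-2-(2-methylbut-3-en-2-yl)indol-3-yl]prop-2-enoate (lithium cis to the ester, not isolated) | CO/C([Li])=C(/C(=O)OC)c1c(C(C)(C)C=C)n([Li])c2ccccc12 | intermediate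
10 | methyl 6-lithio-3,6-dimethoxy-4-oxo-2,5-bis[1-lithio-2-(2-methylbut-3-en-2-yl)indol-3-yl]hexa-2,5-dienoate (ester cis to the ketone across C2=C3, lithium cis to the ketone across C5=C6, not isolated) | CO/C([Li])=C(/C(=O)/C(OC)=C(\C(=O)OC)c1c(C(C)(C)C=C)n([Li])c2ccccc12)c1c(C(C)(C)C=C)n([Li])c2ccccc12 | intermediate
11 | 2,5-dimethoxy-3,6-bis[2-(2-methylbut-3-en-2-yl)-1H-indol-3-yl]cyclohexa-2,5-diene-1,4-dione (CNP0331285.0) | C=CC(C)(C)c1[nH]c2ccccc2c1C1=C(OC)C(=O)C(c2c(C(C)(C)C=C)[nH]c3ccccc23)=C(OC)C1=O | target

Total step count: 5. Longest linear sequence: 5 steps (steps 1 to 5 through borane 3; 4 steps counted from indole ester 4).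

Steps most likely to fail

Step 5 (proposed new method). The vinyllithium may add a second time to the ketone of 10 or to the quinone carbonyls, or the intermolecular acylation at the hindered ester may be outrun by decomposition of the lithio species on warming. The fallback uses known chemistry, sets out from 6 and comes back to the route at 11. Crossed Claisen condensation of 6 with dimethyl oxalate (NaOMe, THF/MeOH) should give dimethyl 2-[2-(2-methylbut-3-en-2-yl)-1H-indol-3-yl]-3-oxobutanedioate F1. Krapcho dealkoxycarbonylation (LiCl, wet DMSO, 120 °C) should remove the ester on the indolyl-bearing carbon and give methyl 3-[2-(2-methylbut-3-en-2-yl)-1H-indol-3-yl]-2-oxopropanoate F2. Head-to-tail double Claisen (Dieckmann-type) self-condensation of F2 (NaOMe, MeOH, reflux) copies the presumed biosynthetic assembly of this quinone family and closes the ring at the bonds between the indolyl-bearing carbons and the carbonyl carbons. It should give 2,5-dihydroxy-3,6-bis[2-(2-methylbut-3-en-2-yl)-1H-indol-3-yl]cyclohexa-2,5-diene-1,4-dione F3. O-Methylation of the two vinylogous acid hydroxyls (Me2SO4, K2CO3, acetone) then gives 11.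

Step 2. Triethylamine may remove HCl from chloroindolenine 5 toward the ester-activated CH2, or 5 may rearrange before the allyl transfer, so that C2 is never alkylated. The fallback sets out from 4 and comes back at 6. Bromination of 4 at C2 with N-bromosuccinimide (CH2Cl2, 0 °C) should give methyl 2-(2-bromo-1H-indol-3-yl)acetate F4. A branch-selective Suzuki–Miyaura coupling of F4 with commercial prenylboronic acid pinacol ester (Pd(OAc)2, a bulky electron-rich phosphine such as 1,1'-bis(di-tert-butylphosphino)ferrocene, K3PO4, aqueous THF) transfers the allyl group with allylic transposition and should give 6.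

Step 4. Methylation may take place at the indole nitrogen or at carbon, or may give the (Z)-enol ether, whose vinylic hydrogen is anti to the ester and cannot lead to a ring in step 5. The fallback sets out from 7 and comes back at 8. Acetalisation of the formyl group (HC(OMe)3, MeOH, catalytic pyridinium p-toluenesulfonate) should give methyl 3,3-dimethoxy-2-[2-(2-methylbut-3-en-2-yl)-1H-indol-3-yl]propanoate F5. Elimination of methanol (TMSOTf, i-Pr2NEt, CH2Cl2, −20 °C to rt) proceeds through the oxocarbenium ion with loss of the ester α-proton and should favour the conjugated (E) isomer 8.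

Further compounds
F1 | step 5 | dimethyl 2-[2-(2-methylbut-3-en-2-yl)-1H-indol-3-yl]-3-oxobutanedioate (racemic, enolisable) | COC(=O)C(=O)C(C(=O)OC)c1c(C(C)(C)C=C)[nH]c2ccccc12
F2 | step 5 | methyl 3-[2-(2-methylbut-3-en-2-yl)-1H-indol-3-yl]-2-oxopropanoate | COC(=O)C(=O)Cc1c(C(C)(C)C=C)[nH]c2ccccc12
F3 | step 5 | 2,5-dihydroxy-3,6-bis[2-(2-methylbut-3-en-2-yl)-1H-indol-3-yl]cyclohexa-2,5-diene-1,4-dione | C=CC(C)(C)c1[nH]c2ccccc2c1C1=C(O)C(=O)C(c2c(C(C)(C)C=C)[nH]c3ccccc23)=C(O)C1=O
F4 | step 2 | methyl 2-(2-bromo-1H-indol-3-yl)acetate | COC(=O)Cc1c(Br)[nH]c2ccccc12
F5 | step 4 | methyl 3,3-dimethoxy-2-[2-(2-methylbut-3-en-2-yl)-1H-indol-3-yl]propanoate (racemic) | COC(=O)C(C(OC)OC)c1c(C(C)(C)C=C)[nH]c2ccccc12
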